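The plan cuts the two CH2–CH2 edges C6–C7 (ring B) and C11–C12 (ring C). These are the only ring bonds around the congested C8–C9 axis that touch no stereocentre. All eight stereocentres and the hindered bonds C8–C9 and C8–C14 are therefore fixed first. This is done in an open tetravinyl compound in which an 8-oxabicyclo[3.2.1]octane (ring A) and a cyclohexene (ring D) are joined only through C8, by enolate alkylation and then an Ireland–Claisen rearrangement. One double ring-closing metathesis then closes ring B and, last, ring C. Hydrogenation of the three ring alkenes finishes the synthesis.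

Key step: step 20

Remark (numbering): ring A = C1–C5, C9, C10 (cycloheptane, O bridging C3 and C10). Ring B = C5–C9. Ring C = C8, C9, C11–C14. Ring D = C13–C18. Methyl groups sit on C4 (two), C10, C13, C14 and C17, and the 4-methylpent-3-enyl chain on C17. "Exo" means syn to the oxygen bridge.

Remark (assumption): the antipodes of BINAP and of the CBS catalysts are those expected by analogy to give the drawn configurations. If the sense of induction is opposite, the other antipode is used.

Step 1
Reactants: 1 (±)-linalool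
Product: 2 2-(2-bromopropan-2-yl)-5-methyl-5-vinyltetrahydrofuran
Conditions: NBS, CH2Cl2, 0 °C
Reagents that add atoms: N-bromosuccinimide, O=C1CCC(=O)N1Br
Why: Bromoetherification, in which the bromonium ion of the electron-rich trisubstituted alkene is opened 5-exo by the tertiary alcohol; both stereocentres are erased in step 2.

Step 2
Reactants: 2 2-(2-bromopropan-2-yl)-5-methyl-5-vinyltetrahydrofuran
Product: 4 karahanaenone (2,2,5-trimethylcyclohept-4-en-1-one), via enol ether 3 (not isolated)
Conditions: 2,4,6-collidine, 170 °C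
Reagents that add atoms: none
Why: E2 loss of HBr gives the allyl vinyl ether 3, whose ring-expanding Claisen rearrangement forms the C4–C5 bond and delivers the achiral seven-membered ketone.

Step 3
Reactants: 4 karahanaenone
Product: 5 (S)-2,2,5-trimethylcyclohept-4-en-1-ol
Conditions: (R)-Me-CBS oxazaborolidine (10 mol %), catecholborane, toluene, −78 °C
Reagents that add atoms: none
Why: CBS reduction, in which the catalyst distinguishes the quaternary C4 flank from the CH2 flank and sets C3, while catecholborane leaves the alkene alone.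

Step 4
Reactants: 5 (S)-2,2,5-trimethylcyclohept-4-en-1-ol
Product: 7 (1R,5S)-1,4,4-trimethyl-8-oxabicyclo[3.2.1]octan-2-ol, via epoxy alcohol 6 (not isolated)
Conditions: mCPBA, NaHCO3, CH2Cl2, 0 °C; then camphorsulfonic acid (cat.), rt
Reagents that add atoms: 3-chloroperoxybenzoic acid, OOC(=O)c1cccc(Cl)c1
Why: Prilezhaev epoxidation followed by acid-catalysed transannular epoxide opening at the tertiary C10; the C3 oxygen can bridge only on its own face, so C10 is set by C3, and the C9 carbinol epimers converge in step 5.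

Step 5
Reactants: 7 (1R,5S)-1,4,4-trimethyl-8-oxabicyclo[3.2.1]octan-2-ol
Product: 8 (1R,5S)-1,4,4-trimethyl-8-oxabicyclo[3.2.1]octan-2-one
Conditions: n-Pr4N[RuO4] (5 mol %), N-methylmorpholine N-oxide, 4 Å sieves, CH2Cl2, rt
Reagents that add atoms: none
Why: Ley–Griffith oxidation of a secondary alcohol, mild enough for the tertiary ether bridge.

Step 6
Reactants: 8 (1R,5S)-1,4,4-trimethyl-8-oxabicyclo[3.2.1]octan-2-one
Product: 9 (1R,5S)-1,4,4-trimethyl-8-oxabicyclo[3.2.1]oct-2-en-2-yl triflate
Conditions: KN(SiMe3)2, THF, −78 °C; PhNTf2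
Reagents that add atoms: N-phenylbis(trifluoromethanesulfonimide), O=S(=O)(N(c1ccccc1)S(=O)(=O)C(F)(F)F)C(F)(F)F
Why: Enol triflate formation, regiospecific because C10 is a quaternary bridgehead and only C5 carries protons.

Step 7
Reactants: 9 (1R,5S)-1,4,4-trimethyl-8-oxabicyclo[3.2.1]oct-2-en-2-yl triflate
Product: 10 methyl (1R,5S)-1,4,4-trimethyl-8-oxabicyclo[3.2.1]oct-2-ene-2-carboxylate
Conditions: Pd(OAc)2 (5 mol %), PPh3, CO (1 atm), MeOH, Et3N, DMF, 50 °C
Reagents that add atoms: carbon monoxide, [C-]#[O+]; methanol, CO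
Why: Palladium-catalysed methoxycarbonylation (oxidative addition to zerovalent palladium, CO insertion, methanolysis) installs C11 as the activating ester.

Step 8
Reactants: 10 methyl (1R,5S)-1,4,4-trimethyl-8-oxabicyclo[3.2.1]oct-2-ene-2-carboxylate
Product: 12 methyl (1R,3R,5S)-1,4,4-trimethyl-3-exo-vinyl-8-oxabicyclo[3.2.1]octane-2-carboxylate, via silyl ketene acetal 11 (not isolated)
Conditions: CH2=CHMgBr, CuBr·SMe2 (20 mol %), Me3SiCl, THF, −78 to −30 °C; then 1 M HCl
Reagents that add atoms: vinylmagnesium bromide, C=C[Mg]Br; chlorotrimethylsilane, C[Si](C)(C)Cl (silicon stays only in 11)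
Why: Copper-catalysed conjugate addition accelerated by Me3SiCl; as in related bicyclo[3.2.1]oct-2-ene-2-carboxylates the nucleophile enters C5 from the exo face, away from the C1–C2 bridge, which sets C5, and the C9 epimer mixture is erased in step 15.

Step 9
Reactants: 13 tert-butyl 2-methyl-3-oxobutanoate; 14 methyl vinyl ketone
Product: 15 tert-butyl (S)-2-acetyl-2-methyl-5-oxohexanoate
Conditions: [Pd((S)-BINAP)(OH2)2](OTf)2 (5 mol %), THF, −20 °C
Reagents that add atoms: none
Why: Catalytic enantioselective Michael addition through a chiral palladium enolate of the β-keto ester, whose shielded face sets the quaternary C13.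

Step 10
Reactants: 15 tert-butyl (S)-2-acetyl-2-methyl-5-oxohexanoate
Product: 16 tert-butyl (S)-1,2-dimethyl-4-oxocyclohex-2-ene-1-carboxylate
Conditions: pyrrolidine (30 mol %), AcOH, toluene, 80 °C
Reagents that add atoms: none
Why: Intramolecular aldol condensation (second half of a Robinson annulation), in which the terminal methyl ketone attacks the acetyl group as in the formation of Hagemann-type esters and closes ring D with the C14 methyl group in place.

Step 11
Reactants: 16 tert-butyl (S)-1,2-dimethyl-4-oxocyclohex-2-ene-1-carboxylate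
Product: 17 tert-butyl (1S)-1,2,5-trimethyl-4-oxocyclohex-2-ene-1-carboxylate
Conditions: LiN(i-Pr)2, THF, −78 °C; MeI
Reagents that add atoms: methyl iodide, CI
Why: Kinetic α′-deprotonation gives the cross-conjugated dienolate, which is methylated at C17; the epimer mixture is erased in step 12.

Step 12
Reactants: 17 tert-butyl (1S)-1,2,5-trimethyl-4-oxocyclohex-2-ene-1-carboxylate; 18 5-iodo-2-methylpent-2-ene
Product: 19 tert-butyl (1S,5S)-1,2,5-trimethyl-5-(4-methylpent-3-en-1-yl)-4-oxocyclohex-2-ene-1-carboxylate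
Conditions: LiN(i-Pr)2, THF/DMPU, −78 °C; 18, to 0 °C
Reagents that add atoms: none
Why: Alkylation of the cross-conjugated lithium dienolate; allylic strain with the C14 methyl group keeps the tert-butyl ester on C13 pseudoaxial, so the iodide should approach C17 from the opposite face, which places the chain cis to the C13 methyl group.

Step 13
Reactants: 19 tert-butyl (1S,5S)-1,2,5-trimethyl-5-(4-methylpent-3-en-1-yl)-4-oxocyclohex-2-ene-1-carboxylate
Product: 20 tert-butyl (1S,4R,5S)-4-hydroxy-1,2,5-trimethyl-5-(4-methylpent-3-en-1-yl)cyclohex-2-ene-1-carboxylate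
Conditions: (S)-Me-CBS oxazaborolidine (20 mol %), catecholborane, toluene, −78 °C
Reagents that add atoms: none
Why: CBS reduction (1,2-selective); the catalyst distinguishes the quaternary C17 flank from the alkene flank and should leave the C16 hydroxyl cis to the chain and to the C13 methyl group.

Step 14
Reactants: 20 tert-butyl (1S,4R,5S)-4-hydroxy-1,2,5-trimethyl-5-(4-methylpent-3-en-1-yl)cyclohex-2-ene-1-carboxylate
Product: 21 bromoacetate of 20
Conditions: BrCH2COBr, pyridine, CH2Cl2, 0 °C
Reagents that add atoms: bromoacetyl bromide, BrCC(Br)=O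
Why: O-Acylation with a small, highly reactive acyl bromide copes with the hindered allylic alcohol and brings in C7 and C8.

Step 15
Reactants: 12 methyl (1R,3R,5S)-1,4,4-trimethyl-3-exo-vinyl-8-oxabicyclo[3.2.1]octane-2-carboxylate; 21 bromoacetate of 20
Product: 22 triester (ester of 20 with the 2-exo-methoxycarbonyl-3-exo-vinyl ring A 2-endo-acetic acid)
Conditions: LiN(i-Pr)2, THF/DMPU, −78 °C; 21, −78 to −40 °C
Reagents that add atoms: none
Why: Ester enolate alkylation; the exocyclic enolate at C9 is attacked on its endo (equatorial) face, away from the axial C4 methyl group and trans to the exo vinyl group, which sets the quaternary C9 with CO2Me (C11) exo and CH2 (C8) endo, and at low temperature the C10–O bond lies near the nodal plane of the enolate so that β-elimination should not compete.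

Step 16
Reactants: 22 triester
Product: 25 rearranged acid (C8 bearing H and CO2H joins C9 to the new quaternary C14), via silyl ketene acetal 23 (not isolated), via silyl ester 24 (not isolated)
Conditions: LiN(i-Pr)2, t-BuMe2SiCl, THF/DMPU, −78 °C; then toluene, 90 °C; then K2CO3, MeOH/H2O, acidify
Reagents that add atoms: tert-butyldimethylsilyl chloride, CC(C)(C)[Si](C)(C)Cl (silicon stays only in 23 and 24)
Why: Ireland–Claisen rearrangement; only the C8 methylene is enolisable, DMPU favours the (Z)-ketene acetal (C9 cis to OSi), and the suprafacial [3,3] shift through the boat transition state usual for cyclohexenyl esters transfers the C16 configuration to C14 (new bond cis to the C13 methyl group, trans to the ester) while the bulky C9 residue points away from ring D, which sets C8.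

Step 17
Reactants: 25 rearranged acid
Product: 26 triol (primary alcohols at C7, C11 and C12)
Conditions: LiAlH4, THF, reflux
Reagents that add atoms: none
Why: Exhaustive hydride reduction of the acid and of both hindered esters under forcing conditions; alkenes and the ether bridge are inert.

Step 18
Reactants: 26 triol
Product: 27 trialdehyde
Conditions: Dess–Martin periodinane, NaHCO3, CH2Cl2, 0 °C to rt
Reagents that add atoms: none
Why: Dess–Martin oxidation is near neutral, so the only epimerisable centre (C8, α to the C7 aldehyde) should be kept.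

Step 19
Reactants: 27 trialdehyde
Product: 28 tetravinyl hexaene (vinyl groups on C5, C8, C9 and C13)
Conditions: Ph3PCH3Br, KN(SiMe3)2, THF, −78 to 0 °C
Reagents that add atoms: methyltriphenylphosphonium bromide, C[P+](c1ccccc1)(c1ccccc1)c1ccccc1.[Br-]
Why: Threefold Wittig methylenation; the small unstabilised ylide reaches neopentyl aldehydes and adds faster than it enolises the C7 aldehyde at low temperature.

Step 20
Reactants: 28 tetravinyl hexaene
Product: 30 pentacyclic tetraene (6-ene, 11-ene, 15-ene and side-chain alkene), via ring B cyclopentene 29 (not isolated)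
Conditions: second-generation Hoveyda–Grubbs catalyst RuCl2(H2IMes)(=CH-C6H4-2-O-i-Pr) (2 × 10 mol %), toluene (1 mM), 100 °C, argon sparge
Reagents that add atoms: none
Why: Double ring-closing olefin metathesis (Chauvin cycle of [2+2] cycloaddition and cycloreversion at a ruthenium alkylidene, ethene lost twice). The catalyst should load first on the least hindered vinyl groups, those on the tertiary carbons C5 and C8, so the 1,6-diene closes ring B as a trans-fused cyclopentene (29); only then does an alkylidene form on one of the two neopentyl vinyl groups and the 1,7-diene C11/C12 closes ring C as a cyclohexene, the last ring of the skeleton. No stereocentre is created: C5, C8, C9, C13 and C14 are already in place, and the cis B/C and trans C/D fusions follow from them because the exo vinyl group on C9 and the vinyl group on C13 lie gauche across the C8–C14 bond. The selectivity needed is the pairing of four vinyl groups: C7/C11 and C6/C11 would give cyclobutenes, and C7/C12 gives a strained trans-fused cyclopentene that leaves two vinyl groups without a partner and is reopened by ethene, so the reversible process should drain into 30. The unstrained ring D alkene, flanked by C14 and C17, and the trisubstituted side-chain alkene are poor substrates and should stay untouched.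

Step 21
Reactants: 30 pentacyclic tetraene
Product: 31 target CNP0284367.1
Conditions: H2 (50 bar), RhCl(PPh3)3 (20 mol %), benzene/EtOH, 50 °C
Reagents that add atoms: none
Why: Homogeneous hydrogenation with RhCl(PPh3)3, which reduces cis-disubstituted alkenes but is very slow with trisubstituted ones, so the three ring alkenes should be saturated and the side-chain alkene kept; no stereocentre is formed.

Compound list
1 | (±)-linalool (3,7-dimethylocta-1,6-dien-3-ol) | CC(C)=CCCC(C)(O)C=C | starting material
2 | 2-(2-bromopropan-2-yl)-5-methyl-5-vinyltetrahydrofuran (racemic diastereomer mixture) | CC(C)(Br)C1CCC(C)(C=C)O1 | intermediate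
3 | 5-methyl-2-(propan-2-ylidene)-5-vinyltetrahydrofuran | CC(C)=C1CCC(C)(C=C)O1 | intermediate
4 | karahanaenone (2,2,5-trimethylcyclohept-4-en-1-one) | CC1=CCC(C)(C)C(=O)CC1 | intermediate
5 | (S)-2,2,5-trimethylcyclohept-4-en-1-ol | O[C@H]1CCC(C)=CCC1(C)C | intermediate
6 | 4,5-epoxide of 5 (both epoxide faces) | O[C@H]1CCC2(C)OC2CC1(C)C | intermediate
7 | (1R,5S)-1,4,4-trimethyl-8-oxabicyclo[3.2.1]octan-2-ol (carbinol epimers) | OC1CC(C)(C)[C@@H]2CC[C@@]1(C)O2 | intermediate
8 | (1R,5S)-1,4,4-trimethyl-8-oxabicyclo[3.2.1]octan-2-one | O=C1CC(C)(C)[C@@H]2CC[C@@]1(C)O2 | intermediate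
9 | (1R,5S)-1,4,4-trimethyl-8-oxabicyclo[3.2.1]oct-2-en-2-yl triflate | O=S(=O)(OC1=CC(C)(C)[C@@H]2CC[C@@]1(C)O2)C(F)(F)F | intermediate
10 | methyl (1R,5S)-1,4,4-trimethyl-8-oxabicyclo[3.2.1]oct-2-ene-2-carboxylate | COC(=O)C1=CC(C)(C)[C@@H]2CC[C@@]1(C)O2 | intermediate
11 | trimethylsilyl ketene acetal of 12 (vinyl exo) | COC(O[Si](C)(C)C)=C1[C@@H](C=C)C(C)(C)[C@@H]2CC[C@@]1(C)O2 | intermediate
12 | methyl (1R,3R,5S)-1,4,4-trimethyl-3-exo-vinyl-8-oxabicyclo[3.2.1]octane-2-carboxylate (C-2 epimers) | COC(=O)C1[C@@H](C=C)C(C)(C)[C@@H]2CC[C@@]1(C)O2 | intermediate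
13 | tert-butyl 2-methyl-3-oxobutanoate (racemic) | CC(=O)C(C)C(=O)OC(C)(C)C | starting material
14 | methyl vinyl ketone (but-3-en-2-one) | C=CC(C)=O | starting material
15 | tert-butyl (S)-2-acetyl-2-methyl-5-oxohexanoate | CC(=O)CC[C@](C)(C(=O)OC(C)(C)C)C(C)=O | intermediate
16 | tert-butyl (S)-1,2-dimethyl-4-oxocyclohex-2-ene-1-carboxylate | O=C1CC[C@](C)(C(=O)OC(C)(C)C)C(C)=C1 | intermediate
17 | tert-butyl (1S)-1,2,5-trimethyl-4-oxocyclohex-2-ene-1-carboxylate (C-5 epimers) | CC1C[C@](C)(C(=O)OC(C)(C)C)C(C)=CC1=O | intermediate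
18 | 5-iodo-2-methylpent-2-ene | CC(C)=CCCI | starting material
19 | tert-butyl (1S,5S)-1,2,5-trimethyl-5-(4-methylpent-3-en-1-yl)-4-oxocyclohex-2-ene-1-carboxylate (chain cis to the C-1 methyl group) | CC(C)=CCC[C@@]1(C)C[C@](C)(C(=O)OC(C)(C)C)C(C)=CC1=O | intermediate
20 | tert-butyl (1S,4R,5S)-4-hydroxy-1,2,5-trimethyl-5-(4-methylpent-3-en-1-yl)cyclohex-2-ene-1-carboxylate (OH cis to chain and C-1 methyl group) | CC(C)=CCC[C@@]1(C)C[C@](C)(C(=O)OC(C)(C)C)C(C)=C[C@H]1O | intermediate
21 | bromoacetate of 20 | CC(C)=CCC[C@@]1(C)C[C@](C)(C(=O)OC(C)(C)C)C(C)=C[C@H]1OC(=O)CBr | intermediate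
22 | triester: ester of 20 with the ring A acetic acid (C9: CO2Me exo, CH2CO2 endo; C5 vinyl exo) | CC(C)=CCC[C@@]1(C)C[C@](C)(C(=O)OC(C)(C)C)C(C)=C[C@H]1OC(=O)C[C@]2(C(=O)OC)[C@@H](C=C)C(C)(C)[C@@H]3CC[C@@]2(C)O3 | intermediate
23 | (Z)-tert-butyldimethylsilyl ketene acetal of 22 | CC(C)=CCC[C@@]1(C)C[C@](C)(C(=O)OC(C)(C)C)C(C)=C[C@H]1O/C(O[Si](C)(C)C(C)(C)C)=C/[C@]2(C(=O)OC)[C@@H](C=C)C(C)(C)[C@@H]3CC[C@@]2(C)O3 | intermediate
24 | tert-butyldimethylsilyl ester of 25 | CC(C)=CCC[C@]1(C)C=C[C@](C)([C@@H](C(=O)O[Si](C)(C)C(C)(C)C)[C@]2(C(=O)OC)[C@@H](C=C)C(C)(C)[C@@H]3CC[C@@]2(C)O3)[C@@](C)(C(=O)OC(C)(C)C)C1 | intermediate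
25 | rearranged acid: C8 (H, CO2H) joins C9 of ring A to quaternary C14 of the 15-ene ring D; C8–C14 bond cis to the C13 methyl group | CC(C)=CCC[C@]1(C)C=C[C@](C)([C@@H](C(=O)O)[C@]2(C(=O)OC)[C@@H](C=C)C(C)(C)[C@@H]3CC[C@@]2(C)O3)[C@@](C)(C(=O)OC(C)(C)C)C1 | intermediate
26 | triol (CH2OH on C8, C9 and C13) | CC(C)=CCC[C@]1(C)C=C[C@](C)([C@@H](CO)[C@]2(CO)[C@@H](C=C)C(C)(C)[C@@H]3CC[C@@]2(C)O3)[C@@](C)(CO)C1 | intermediate
27 | trialdehyde (CHO on C8, C9 and C13) | CC(C)=CCC[C@]1(C)C=C[C@](C)([C@@H](C=O)[C@]2(C=O)[C@@H](C=C)C(C)(C)[C@@H]3CC[C@@]2(C)O3)[C@@](C)(C=O)C1 | intermediate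
28 | tetravinyl hexaene (vinyl on C5, C8, C9, C13; 15-ene; side-chain alkene) | CC(C)=CCC[C@]1(C)C=C[C@](C)([C@@H](C=C)[C@]2(C=C)[C@@H](C=C)C(C)(C)[C@@H]3CC[C@@]2(C)O3)[C@@](C)(C=C)C1 | intermediate
29 | ring B cyclopentene (6-ene) still bearing the vinyl groups on C9 and C13 | CC(C)=CCC[C@]1(C)C=C[C@](C)([C@H]2C=C[C@H]3C(C)(C)[C@@H]4CC[C@@](C)(O4)[C@]23C=C)[C@@](C)(C=C)C1 | intermediate
30 | pentacyclic tetraene (6-ene, 11-ene, 15-ene, side-chain alkene) | CC(C)=CCC[C@]1(C)C=C[C@]2(C)[C@H]3C=C[C@H]4C(C)(C)[C@@H]5CC[C@@](C)(O5)[C@@]43C=C[C@@]2(C)C1 | intermediate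
31 | CNP0284367.1 | CC(C)=CCC[C@]1(C)CC[C@]2(C)[C@H]3CC[C@H]4C(C)(C)[C@@H]5CC[C@@](C)(O5)[C@@]43CC[C@@]2(C)C1 | target

Total step count: 21. Longest linear sequence: 15 steps (steps 1–8 and 15–21, from linalool).

Steps most likely to fail

Step 20. Alkylidene formation at the two neopentyl vinyl groups may be too slow. The reaction would then stall after closure of ring B, or the catalyst would decay.
- The fallback sets out from 27.
- One equivalent of Ph3P=CH2 should methylenate only the least hindered aldehyde (C7, on the tertiary C8) and give the diene dialdehyde F1.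
- Ring-closing metathesis of its two accessible vinyl groups gives the ring B cyclopentene dialdehyde F2.
- An intramolecular McMurry coupling of the two neopentyl aldehydes with low-valent titanium (TiCl3(DME)1.5, Zn–Cu couple, DME, reflux) then closes ring C, and the route is rejoined at 30.

Step 16. Steric congestion between C9, C13 and the migrating terminus may stop the sigmatropic shift, or poor control of the ketene acetal geometry may erode the configuration at C8.
- The fallback sets out from 12 and 19 and forms the C8–C14 bond by a polar conjugate addition.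
- Alkylation of 12 with methyl bromoacetate as in step 15 gives the dimethyl ester F3.
- LiN(i-Pr)2 and Me3SiCl give its silyl ketene acetal F4.
- A Mukaiyama–Michael addition of F4 to enone 19 (TiCl4, CH2Cl2, −78 °C, attack on C14 anti to the pseudoaxial ester) gives the keto triester F5.
- KN(SiMe3)2 and PhNTf2 give the enol triflate F6, since only C15 is enolisable.
- Formate reduction (Pd(OAc)2, PPh3, HCO2H, n-Bu3N) gives the 15-ene triester F7.
- LiAlH4 converts F7 into 26, where the route is rejoined.

Step 21. The two alkenes flanked by quaternary carbons may be reduced incompletely, or chemoselectivity may be lost through saturation of the side-chain alkene under the forcing conditions.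
- The fallback sets out from 30.
- One equivalent of mCPBA should epoxidise only the electron-rich trisubstituted side-chain alkene and give the epoxy triene F8.
- Heterogeneous hydrogenation (H2, Pd/C, EtOAc, pressure) saturates the three ring alkenes and gives the saturated epoxide F9.
- Oxygen transfer to PPh3 (MeReO3 cat., benzene) restores the alkene, whose geometry is irrelevant, and the route is rejoined at 31.

Further compounds
F1 | step 20 | diene dialdehyde (vinyl on C5 and C8, CHO on C9 and C13) | CC(C)=CCC[C@]1(C)C=C[C@](C)([C@@H](C=C)[C@]2(C=O)[C@@H](C=C)C(C)(C)[C@@H]3CC[C@@]2(C)O3)[C@@](C)(C=O)C1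
F2 | step 20 | ring B cyclopentene dialdehyde (CHO on C9 and C13) | CC(C)=CCC[C@]1(C)C=C[C@](C)([C@H]2C=C[C@H]3C(C)(C)[C@@H]4CC[C@@](C)(O4)[C@]23C=O)[C@@](C)(C=O)C1
F3 | step 16 | dimethyl ester (C9: CO2Me exo, CH2CO2Me endo; C5 vinyl exo) | COC(=O)C[C@]1(C(=O)OC)[C@@H](C=C)C(C)(C)[C@@H]2CC[C@@]1(C)O2
F4 | step 16 | trimethylsilyl ketene acetal of F3 | COC(O[Si](C)(C)C)=C[C@]1(C(=O)OC)[C@@H](C=C)C(C)(C)[C@@H]2CC[C@@]1(C)O2
F5 | step 16 | keto triester (C16 ketone, C8–C14 bond in place) | CC(C)=CCC[C@]1(C)C(=O)C[C@](C)([C@@H](C(=O)OC)[C@]2(C(=O)OC)[C@@H](C=C)C(C)(C)[C@@H]3CC[C@@]2(C)O3)[C@@](C)(C(=O)OC(C)(C)C)C1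
F6 | step 16 | C16 enol triflate of F5 | CC(C)=CCC[C@]1(C)C(OS(=O)(=O)C(F)(F)F)=C[C@](C)([C@@H](C(=O)OC)[C@]2(C(=O)OC)[C@@H](C=C)C(C)(C)[C@@H]3CC[C@@]2(C)O3)[C@@](C)(C(=O)OC(C)(C)C)C1
F7 | step 16 | 15-ene triester (methyl ester of 25) | CC(C)=CCC[C@]1(C)C=C[C@](C)([C@@H](C(=O)OC)[C@]2(C(=O)OC)[C@@H](C=C)C(C)(C)[C@@H]3CC[C@@]2(C)O3)[C@@](C)(C(=O)OC(C)(C)C)C1
F8 | step 21 | epoxy triene (side-chain epoxide of 30, epoxide epimers) | CC1(C)OC1CC[C@]2(C)C=C[C@]3(C)[C@H]4C=C[C@H]5C(C)(C)[C@@H]6CC[C@@](C)(O6)[C@@]54C=C[C@@]3(C)C2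
F9 | step 21 | saturated epoxide (side-chain epoxide of 31, epoxide epimers) | CC1(C)OC1CC[C@]2(C)CC[C@]3(C)[C@H]4CC[C@H]5C(C)(C)[C@@H]6CC[C@@](C)(O6)[C@@]54CC[C@@]3(C)C2
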